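**Strategy**

Everything rests on one disconnection, the C9–C10 bond of the trans-decalin. The target shows C4 and C9 anti to each other across the C5–C10 bond shared by rings A and B, which is the geometry of rearside attack on a C4–C5–C10 cyclopropane, and its C8(17) methylene is the trace of an allylsilane. Lewis-acid opening of the strained C4–C10 bond of an acceptor-activated cyclopropane by C9 therefore closes ring B, enlarges a cyclopentanone to ring A and sets C9 and C10 in one operation. The precursor is a 5-methyl-2-oxobicyclo[3.1.0]hexane-1-carboxylate whose cyclopropane CH (labdane C5) carries a chain with a Z-configured trisubstituted allylsilane and the citronellol-derived C13 centre.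

Key step: step 13

**Remarks on the chemistry**

- Labdane numbering (C1–C20, O15) is used for all intermediates; the allylsilane double bond needed has C7 and C11 trans, which is Z under the CIP rules because CH2Si outranks CH2C at C8.
- The sense of induction of the CuOTf–bis(oxazoline) catalyst in step 12 is assumed; the ligand enantiomer that delivers the (1R,5R,6R) bicycle is the one to be used.
- The C19 carboxyl is carried as a 2-(trimethylsilyl)ethyl ester, so that the hindered axial ester and the O15 silyl ether fall together to fluoride.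

**Route**

Step 1
Reactants: 1 (S)-citronellol
Product: 2 tert-butyl{[(3S)-3,7-dimethyloct-6-en-1-yl]oxy}diphenylsilane
Conditions: TBDPSCl, imidazole, CH2Cl2, 0 °C to rt
Reagents that add atoms: tert-butyl(chloro)diphenylsilane, CC(C)(C)[Si](Cl)(c1ccccc1)c1ccccc1
Why: Silyl ether formation at the primary alcohol is routine, and the TBDPS group should survive every later step up to the fluoride treatment while the C13 centre is untouched.

Step 2
Reactants: 2 tert-butyl{[(3S)-3,7-dimethyloct-6-en-1-yl]oxy}diphenylsilane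
Product: 4 (4S)-6-[(tert-butyldiphenylsilyl)oxy]-4-methylhexanal, via ozonide 3 (not isolated)
Conditions: O3, CH2Cl2, −78 °C; then PPh3, −78 °C to rt
Reagents that add atoms: ozone, O=[O+][O-]
Why: Ozonolysis with reductive work-up cleaves the trisubstituted alkene, so that the aldehyde carbon becomes C9 and the chain C9, C11–C15 with its C16 methyl has the correct carbon count.

Step 3
Reactants: 5 (2-bromoprop-2-en-1-yl)trimethylsilane; 4 (4S)-6-[(tert-butyldiphenylsilyl)oxy]-4-methylhexanal
Product: 7 (6S)-8-[(tert-butyldiphenylsilyl)oxy]-6-methyl-2-[(trimethylsilyl)methyl]oct-1-en-3-ol (both C3 epimers), via Grignard reagent 6 (not isolated)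
Conditions: Mg, THF, 50 °C; then 4, −78 to 0 °C
Reagents that add atoms: none
Why: Grignard addition of the 2-metallated allylsilane to the aldehyde should give the 2-(silylmethyl)allylic alcohol, whose new carbinol centre is erased in step 4 and therefore needs no control.

Step 4
Reactants: 7 (6S)-8-[(tert-butyldiphenylsilyl)oxy]-6-methyl-2-[(trimethylsilyl)methyl]oct-1-en-3-ol; 8 triethyl orthoacetate
Product: 10 ethyl (4Z,8S)-10-[(tert-butyldiphenylsilyl)oxy]-8-methyl-4-[(trimethylsilyl)methyl]dec-4-enoate, via ketene acetal 9 (not isolated)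
Conditions: 8 (excess, as solvent), EtCO2H (5 mol %), 138 °C, EtOH distilled off
Reagents that add atoms: none
Why: Johnson–Claisen rearrangement through a chair with the C11 chain equatorial should place C7 trans to C11, which sets the Z-configured C8=C9 allylsilane and brings in C5–C7.

Step 5
Reactants: 10 ethyl (4Z,8S)-10-[(tert-butyldiphenylsilyl)oxy]-8-methyl-4-[(trimethylsilyl)methyl]dec-4-enoate
Product: 12 (4Z,8S)-10-[(tert-butyldiphenylsilyl)oxy]-8-methyl-4-[(trimethylsilyl)methyl]dec-4-enal, via aluminium hemiacetal 11 (not isolated)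
Conditions: i-Bu2AlH (1.05 equiv), CH2Cl2, −78 °C; then MeOH, aq. potassium sodium tartrate
Reagents that add atoms: none
Why: Half-reduction of an unhindered ethyl ester by i-Bu2AlH at low temperature stops at the tetrahedral aluminium hemiacetal, which releases the aldehyde (C5) on work-up.

Step 6
Reactants: 12 (4Z,8S)-10-[(tert-butyldiphenylsilyl)oxy]-8-methyl-4-[(trimethylsilyl)methyl]dec-4-enal; 13 ethyl 2-(triphenyl-λ5-phosphanylidene)propanoate
Product: 14 ethyl (2E,6Z,10S)-12-[(tert-butyldiphenylsilyl)oxy]-2,10-dimethyl-6-[(trimethylsilyl)methyl]dodeca-2,6-dienoate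
Conditions: CH2Cl2, rt
Reagents that add atoms: none
Why: Wittig olefination with the α-methyl stabilised ylide is reliably E-selective, which puts C6 cis to the C20 methyl on the C5=C10 alkene.

Step 7
Reactants: 14 ethyl (2E,6Z,10S)-12-[(tert-butyldiphenylsilyl)oxy]-2,10-dimethyl-6-[(trimethylsilyl)methyl]dodeca-2,6-dienoate
Product: 15 (2E,6Z,10S)-12-[(tert-butyldiphenylsilyl)oxy]-2,10-dimethyl-6-[(trimethylsilyl)methyl]dodeca-2,6-dien-1-ol
Conditions: i-Bu2AlH (2.2 equiv), CH2Cl2, −78 to 0 °C; then aq. potassium sodium tartrate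
Reagents that add atoms: none
Why: 1,2-Reduction of the enoate by i-Bu2AlH should give the allylic alcohol (C1) without touching either alkene.

Step 8
Reactants: 15 (2E,6Z,10S)-12-[(tert-butyldiphenylsilyl)oxy]-2,10-dimethyl-6-[(trimethylsilyl)methyl]dodeca-2,6-dien-1-ol
Product: 16 (2E,6Z,10S)-1-bromo-12-[(tert-butyldiphenylsilyl)oxy]-2,10-dimethyl-6-[(trimethylsilyl)methyl]dodeca-2,6-diene
Conditions: CBr4, PPh3, CH2Cl2, 0 °C; used crude
Reagents that add atoms: tetrabromomethane, BrC(Br)(Br)Br
Why: Appel bromination converts the primary allylic alcohol by SN2 displacement under neutral conditions, which spares the allylsilane and both alkene geometries.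

Step 9
Reactants: 17 2,2,6-trimethyl-4H-1,3-dioxin-4-one; 18 2-(trimethylsilyl)ethan-1-ol
Product: 20 2-(trimethylsilyl)ethyl 3-oxobutanoate, via acetylketene 19 (not isolated)
Conditions: xylene, 140 °C, acetone distilled off
Reagents that add atoms: none
Why: Thermal retro-[4+2] cleavage of the dioxinone releases acetylketene, which the alcohol traps (acetoacetylation).

Step 10
Reactants: 20 2-(trimethylsilyl)ethyl 3-oxobutanoate; 16 (2E,6Z,10S)-1-bromo-12-[(tert-butyldiphenylsilyl)oxy]-2,10-dimethyl-6-[(trimethylsilyl)methyl]dodeca-2,6-diene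
Product: 22 2-(trimethylsilyl)ethyl (6E,10Z,14S)-16-[(tert-butyldiphenylsilyl)oxy]-6,14-dimethyl-3-oxo-10-[(trimethylsilyl)methyl]hexadeca-6,10-dienoate, via dianion 21 (not isolated)
Conditions: 20 (2 equiv), NaH, THF, 0 °C; n-BuLi, 0 °C; then 16, 0 °C
Reagents that add atoms: none
Why: The acetoacetate dianion alkylates at its more reactive γ-carbon with the allylic bromide (dianion γ-alkylation), which forms C1–C2.

Step 11
Reactants: 22 2-(trimethylsilyl)ethyl (6E,10Z,14S)-16-[(tert-butyldiphenylsilyl)oxy]-6,14-dimethyl-3-oxo-10-[(trimethylsilyl)methyl]hexadeca-6,10-dienoate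
Product: 23 2-(trimethylsilyl)ethyl (6E,10Z,14S)-16-[(tert-butyldiphenylsilyl)oxy]-2-diazo-6,14-dimethyl-3-oxo-10-[(trimethylsilyl)methyl]hexadeca-6,10-dienoate
Conditions: 4-AcNHC6H4SO2N3, Et3N, MeCN, 0 °C to rt
Reagents that add atoms: 4-acetamidobenzenesulfonyl azide, CC(=O)Nc1ccc(cc1)S(=O)(=O)N=[N+]=[N-]
Why: Regitz diazo transfer to the active methylene (C4) of a β-keto ester is general and mild.

Step 12
Reactants: 23 2-(trimethylsilyl)ethyl (6E,10Z,14S)-16-[(tert-butyldiphenylsilyl)oxy]-2-diazo-6,14-dimethyl-3-oxo-10-[(trimethylsilyl)methyl]hexadeca-6,10-dienoate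
Product: 24 2-(trimethylsilyl)ethyl (1R,5R,6R)-6-{(3Z,7S)-9-[(tert-butyldiphenylsilyl)oxy]-7-methyl-3-[(trimethylsilyl)methyl]non-3-en-1-yl}-5-methyl-2-oxobicyclo[3.1.0]hexane-1-carboxylate
Conditions: (CuOTf)2·C6H6 (5 mol %), 2,2'-(propane-2,2-diyl)bis[(4S)-4-tert-butyl-4,5-dihydro-1,3-oxazole] (12 mol %), toluene, rt to 50 °C, slow addition of 23
Reagents that add atoms: none
Why: Intramolecular cyclopropanation by a carbenoid of monovalent copper is stereospecific, so the E alkene puts C6 cis to the C20 methyl, while the chiral bis(oxazoline) selects the alkene face and thereby C4, C5 and C10.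

Step 13
Reactants: 24 2-(trimethylsilyl)ethyl (1R,5R,6R)-6-{(3Z,7S)-9-[(tert-butyldiphenylsilyl)oxy]-7-methyl-3-[(trimethylsilyl)methyl]non-3-en-1-yl}-5-methyl-2-oxobicyclo[3.1.0]hexane-1-carboxylate
Product: 26 2-(trimethylsilyl)ethyl (13S)-15-[(tert-butyldiphenylsilyl)oxy]-3-oxo-18-norlabd-8(17)-en-19-oate (C4 epimeric keto forms plus enol), via aluminium enolate 25 (not isolated)
Conditions: Me2AlCl (2 equiv), CH2Cl2, −78 to −20 °C; then aq. potassium sodium tartrate
Reagents that add atoms: none
Why: Me2AlCl chelates the ketone and ester carbonyls on C4 and polarises the C4–C10 bond, whose tertiary carbon C10 is attacked from the rear by C9 of the allylsilane while chloride takes the silyl group from C17, so that C9–C10 forms, C8=C17 appears and the chelated aluminium enolate 25 is left for protonation on work-up. The closest known reaction type is the acid-promoted stereospecific cyclisation of olefinic cyclopropyl ketones, together with the Hosomi–Sakurai-type opening of acceptor-activated cyclopropanes by allylsilanes. Ring B closes in a 6-endo-trig sense with respect to the C8=C9 bond through a chair, whereas ring A is not closed but arises by enlargement of the cyclopentanone, because the bond that breaks is the one shared by the three- and five-membered rings. C10 is set by inversion, which together with the cis relation of C6 and C20 on the cyclopropane puts the C20 methyl anti to H5, and C9 is set by the Z allylsilane, whose C11 chain sits equatorial in the chair so that H9 ends anti to C20. The step needs cleavage of C4–C10 in preference to C4–C5 and clean inversion: the tertiary C10, the alignment of the ester carbonyl with the C4–C10 bond and a tether that starts at C5 and can reach only C10 through a six-membered transition state secure both, and the proton-scavenging Lewis acid spares the allylsilane from protodesilylation.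

Step 14
Reactants: 26 2-(trimethylsilyl)ethyl (13S)-15-[(tert-butyldiphenylsilyl)oxy]-3-oxo-18-norlabd-8(17)-en-19-oate
Product: 27 2-(trimethylsilyl)ethyl (13S)-15-[(tert-butyldiphenylsilyl)oxy]-3-oxolabd-8(17)-en-19-oate
Conditions: t-BuOK, MeI, THF–t-BuOH, 0 °C to rt
Reagents that add atoms: iodomethane, CI
Why: C-Alkylation of the β-keto ester enolate should occur on the α face, anti to the axial C20 methyl, which makes the new methyl C18 and leaves the ester axial as C19.

Step 15
Reactants: 27 2-(trimethylsilyl)ethyl (13S)-15-[(tert-butyldiphenylsilyl)oxy]-3-oxolabd-8(17)-en-19-oate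
Product: 28 2-(trimethylsilyl)ethyl (13S)-15-[(tert-butyldiphenylsilyl)oxy]-3β-hydroxylabd-8(17)-en-19-oate
Conditions: NaBH4, MeOH–THF, 0 °C
Reagents that add atoms: none
Why: Hydride reduction of the C3 ketone from the less hindered α face should give mainly the equatorial 3β-alcohol, and either epimer serves in the deoxygenation.

Step 16
Reactants: 28 2-(trimethylsilyl)ethyl (13S)-15-[(tert-butyldiphenylsilyl)oxy]-3β-hydroxylabd-8(17)-en-19-oate
Product: 29 2-(trimethylsilyl)ethyl (13S)-15-[(tert-butyldiphenylsilyl)oxy]-3β-[(1H-imidazol-1-ylcarbonothioyl)oxy]labd-8(17)-en-19-oate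
Conditions: 1,1'-thiocarbonyldiimidazole, DMAP (cat.), ClCH2CH2Cl, 80 °C
Reagents that add atoms: 1,1'-thiocarbonyldiimidazole, S=C(n1ccnc1)n1ccnc1
Why: Thioacylation under neutral conditions avoids a free alkoxide, which could trigger retro-aldol cleavage of the β-hydroxy ester.

Step 17
Reactants: 29 2-(trimethylsilyl)ethyl (13S)-15-[(tert-butyldiphenylsilyl)oxy]-3β-[(1H-imidazol-1-ylcarbonothioyl)oxy]labd-8(17)-en-19-oate
Product: 30 2-(trimethylsilyl)ethyl (13S)-15-[(tert-butyldiphenylsilyl)oxy]labd-8(17)-en-19-oate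
Conditions: Bu3SnH, AIBN (cat.), toluene, 110 °C
Reagents that add atoms: none
Why: Barton–McCombie deoxygenation removes the C3 oxygen through a secondary radical that cannot reach the remote exocyclic alkene and is reduced by Bu3SnH.

Step 18
Reactants: 30 2-(trimethylsilyl)ethyl (13S)-15-[(tert-butyldiphenylsilyl)oxy]labd-8(17)-en-19-oate
Product: 31 (13S)-15-hydroxylabd-8(17)-en-19-oic acid
Conditions: Bu4NF (4 equiv), THF, rt to 45 °C; then 1 M HCl to pH 3
Reagents that add atoms: none
Why: Fluoride attacks silicon in both groups, so the 2-(trimethylsilyl)ethyl ester fragments by β-elimination without any attack at the hindered C19 carbonyl and the TBDPS ether is cleaved in the same operation.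

Step 19
Reactants: 31 (13S)-15-hydroxylabd-8(17)-en-19-oic acid
Product: 32 (13S)-15-(formyloxy)labd-8(17)-en-19-oic acid, CNP0494097.1
Conditions: HCO2CH2CF3 (excess), THF, 65 °C
Reagents that add atoms: 2,2,2-trifluoroethyl formate, O=COCC(F)(F)F
Why: Transfer formylation of the primary alcohol by an activated formate ester is selective, since the tertiary neopentyl carboxylic acid does not react and the neutral conditions spare the exocyclic alkene.

**Compound list**

1 | (S)-citronellol, (3S)-3,7-dimethyloct-6-en-1-ol | CC(C)=CCC[C@H](C)CCO | starting material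
2 | tert-butyl{[(3S)-3,7-dimethyloct-6-en-1-yl]oxy}diphenylsilane | CC(C)=CCC[C@H](C)CCO[Si](c1ccccc1)(c1ccccc1)C(C)(C)C | intermediate
3 | 3,3-dimethyl-5-{(3S)-5-[(tert-butyldiphenylsilyl)oxy]-3-methylpentyl}-1,2,4-trioxolane (ozonide, not isolated) | CC1(C)OOC(CC[C@H](C)CCO[Si](c2ccccc2)(c2ccccc2)C(C)(C)C)O1 | intermediate
4 | (4S)-6-[(tert-butyldiphenylsilyl)oxy]-4-methylhexanal | O=CCC[C@H](C)CCO[Si](c1ccccc1)(c1ccccc1)C(C)(C)C | intermediate
5 | (2-bromoprop-2-en-1-yl)trimethylsilane | C=C(Br)C[Si](C)(C)C | starting material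
6 | [3-(trimethylsilyl)prop-1-en-2-yl]magnesium bromide (not isolated) | C=C([Mg]Br)C[Si](C)(C)C | intermediate
7 | (6S)-8-[(tert-butyldiphenylsilyl)oxy]-6-methyl-2-[(trimethylsilyl)methyl]oct-1-en-3-ol, both C3 epimers | C=C(C[Si](C)(C)C)C(O)CC[C@H](C)CCO[Si](c1ccccc1)(c1ccccc1)C(C)(C)C | intermediate
8 | triethyl orthoacetate | CCOC(C)(OCC)OCC | starting material
9 | 1-ethoxyvinyl ether of 7 (mixed ketene acetal, not isolated) | C=C(OCC)OC(CC[C@H](C)CCO[Si](c1ccccc1)(c1ccccc1)C(C)(C)C)C(=C)C[Si](C)(C)C | intermediate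
10 | ethyl (4Z,8S)-10-[(tert-butyldiphenylsilyl)oxy]-8-methyl-4-[(trimethylsilyl)methyl]dec-4-enoate | CCOC(=O)CC/C(C[Si](C)(C)C)=C/CC[C@H](C)CCO[Si](c1ccccc1)(c1ccccc1)C(C)(C)C | intermediate
11 | diisobutylaluminium hemiacetal of 10 (not isolated) | CCOC(O[Al](CC(C)C)CC(C)C)CC/C(C[Si](C)(C)C)=C/CC[C@H](C)CCO[Si](c1ccccc1)(c1ccccc1)C(C)(C)C | intermediate
12 | (4Z,8S)-10-[(tert-butyldiphenylsilyl)oxy]-8-methyl-4-[(trimethylsilyl)methyl]dec-4-enal | O=CCC/C(C[Si](C)(C)C)=C/CC[C@H](C)CCO[Si](c1ccccc1)(c1ccccc1)C(C)(C)C | intermediate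
13 | ethyl 2-(triphenyl-λ5-phosphanylidene)propanoate | CCOC(=O)C(C)=P(c1ccccc1)(c1ccccc1)c1ccccc1 | starting material
14 | ethyl (2E,6Z,10S)-12-[(tert-butyldiphenylsilyl)oxy]-2,10-dimethyl-6-[(trimethylsilyl)methyl]dodeca-2,6-dienoate | CCOC(=O)/C(C)=C/CC/C(C[Si](C)(C)C)=C/CC[C@H](C)CCO[Si](c1ccccc1)(c1ccccc1)C(C)(C)C | intermediate
15 | (2E,6Z,10S)-12-[(tert-butyldiphenylsilyl)oxy]-2,10-dimethyl-6-[(trimethylsilyl)methyl]dodeca-2,6-dien-1-ol | OC/C(C)=C/CC/C(C[Si](C)(C)C)=C/CC[C@H](C)CCO[Si](c1ccccc1)(c1ccccc1)C(C)(C)C | intermediate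
16 | (2E,6Z,10S)-1-bromo-12-[(tert-butyldiphenylsilyl)oxy]-2,10-dimethyl-6-[(trimethylsilyl)methyl]dodeca-2,6-diene | BrC/C(C)=C/CC/C(C[Si](C)(C)C)=C/CC[C@H](C)CCO[Si](c1ccccc1)(c1ccccc1)C(C)(C)C | intermediate
17 | 2,2,6-trimethyl-4H-1,3-dioxin-4-one | CC1=CC(=O)OC(C)(C)O1 | starting material
18 | 2-(trimethylsilyl)ethan-1-ol | C[Si](C)(C)CCO | starting material
19 | acetylketene, but-1-ene-1,3-dione (not isolated) | CC(=O)C=C=O | intermediate
20 | 2-(trimethylsilyl)ethyl 3-oxobutanoate | CC(=O)CC(=O)OCC[Si](C)(C)C | intermediate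
21 | sodium lithium dianion (dienediolate) of 20 (not isolated) | C=C([O-])C=C([O-])OCC[Si](C)(C)C.[Li+].[Na+] | intermediate
22 | 2-(trimethylsilyl)ethyl (6E,10Z,14S)-16-[(tert-butyldiphenylsilyl)oxy]-6,14-dimethyl-3-oxo-10-[(trimethylsilyl)methyl]hexadeca-6,10-dienoate | C[Si](C)(C)CCOC(=O)CC(=O)CC/C(C)=C/CC/C(C[Si](C)(C)C)=C/CC[C@H](C)CCO[Si](c1ccccc1)(c1ccccc1)C(C)(C)C | intermediate
23 | 2-(trimethylsilyl)ethyl (6E,10Z,14S)-16-[(tert-butyldiphenylsilyl)oxy]-2-diazo-6,14-dimethyl-3-oxo-10-[(trimethylsilyl)methyl]hexadeca-6,10-dienoate | C[Si](C)(C)CCOC(=O)C(=[N+]=[N-])C(=O)CC/C(C)=C/CC/C(C[Si](C)(C)C)=C/CC[C@H](C)CCO[Si](c1ccccc1)(c1ccccc1)C(C)(C)C | intermediate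
24 | 2-(trimethylsilyl)ethyl (1R,5R,6R)-6-{(3Z,7S)-9-[(tert-butyldiphenylsilyl)oxy]-7-methyl-3-[(trimethylsilyl)methyl]non-3-en-1-yl}-5-methyl-2-oxobicyclo[3.1.0]hexane-1-carboxylate (precursor of the key step) | C[Si](C)(C)CCOC(=O)[C@@]12C(=O)CC[C@]1(C)[C@H]2CC/C(C[Si](C)(C)C)=C/CC[C@H](C)CCO[Si](c1ccccc1)(c1ccccc1)C(C)(C)C | intermediate
25 | dimethylaluminium enolate of 26, O3-bound and chelated by the ester (not isolated) | C=C1CC[C@@H]2[C@](C)(CCC(O[Al](C)C)=C2C(=O)OCC[Si](C)(C)C)[C@H]1CC[C@H](C)CCO[Si](c1ccccc1)(c1ccccc1)C(C)(C)C | intermediate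
26 | 2-(trimethylsilyl)ethyl (13S)-15-[(tert-butyldiphenylsilyl)oxy]-3-oxo-18-norlabd-8(17)-en-19-oate, 5α-H, 9α-H, 10β-methyl, C4 epimerisable (product of the key step) | C=C1CC[C@@H]2[C@](C)(CCC(=O)C2C(=O)OCC[Si](C)(C)C)[C@H]1CC[C@H](C)CCO[Si](c1ccccc1)(c1ccccc1)C(C)(C)C | intermediate
27 | 2-(trimethylsilyl)ethyl (13S)-15-[(tert-butyldiphenylsilyl)oxy]-3-oxolabd-8(17)-en-19-oate (4α-methyl, 4β-ester) | C=C1CC[C@@H]2[C@](C)(CCC(=O)[C@]2(C)C(=O)OCC[Si](C)(C)C)[C@H]1CC[C@H](C)CCO[Si](c1ccccc1)(c1ccccc1)C(C)(C)C | intermediate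
28 | 2-(trimethylsilyl)ethyl (13S)-15-[(tert-butyldiphenylsilyl)oxy]-3β-hydroxylabd-8(17)-en-19-oate | C=C1CC[C@@H]2[C@](C)(CC[C@H](O)[C@]2(C)C(=O)OCC[Si](C)(C)C)[C@H]1CC[C@H](C)CCO[Si](c1ccccc1)(c1ccccc1)C(C)(C)C | intermediate
29 | 2-(trimethylsilyl)ethyl (13S)-15-[(tert-butyldiphenylsilyl)oxy]-3β-[(1H-imidazol-1-ylcarbonothioyl)oxy]labd-8(17)-en-19-oate | C=C1CC[C@@H]2[C@](C)(CC[C@H](OC(=S)n3ccnc3)[C@]2(C)C(=O)OCC[Si](C)(C)C)[C@H]1CC[C@H](C)CCO[Si](c1ccccc1)(c1ccccc1)C(C)(C)C | intermediate
30 | 2-(trimethylsilyl)ethyl (13S)-15-[(tert-butyldiphenylsilyl)oxy]labd-8(17)-en-19-oate | C=C1CC[C@@H]2[C@](C)(CCC[C@]2(C)C(=O)OCC[Si](C)(C)C)[C@H]1CC[C@H](C)CCO[Si](c1ccccc1)(c1ccccc1)C(C)(C)C | intermediate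
31 | (13S)-15-hydroxylabd-8(17)-en-19-oic acid | C=C1CC[C@@H]2[C@](C)(CCC[C@]2(C)C(=O)O)[C@H]1CC[C@H](C)CCO | intermediate
32 | (13S)-15-(formyloxy)labd-8(17)-en-19-oic acid, (1S,4aR,5S,8aR)-5-[(3S)-5-(formyloxy)-3-methylpentyl]-1,4a-dimethyl-6-methylidenedecahydronaphthalene-1-carboxylic acid, CNP0494097.1 | C=C1CC[C@@H]2[C@](C)(CCC[C@]2(C)C(=O)O)[C@H]1CC[C@H](C)CCOC=O | target

**Step count and risk**

Total: 19 steps. Longest linear sequence: 18 steps (steps 1–8 and 10–19, from (S)-citronellol); step 9 is a one-step side branch.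

The three steps most likely to fail:

Step 13 (key step). The C4–C10 bond may ionise before C9 engages, so that the C10 cation is lost by proton elimination, or the allylsilane may be protodesilylated before ring closure. The fallback gives up the cyclopropane as initiator and closes both rings by an oxidative radical cyclisation that involves no cation at C10. It sets out from 22: C-methylation at C4 (K2CO3, MeI, acetone) would give 2-(trimethylsilyl)ethyl (6E,10Z,14S)-16-[(tert-butyldiphenylsilyl)oxy]-2,6,14-trimethyl-3-oxo-10-[(trimethylsilyl)methyl]hexadeca-6,10-dienoate F1. Treatment of F1 with Mn(OAc)3·2H2O and Cu(OAc)2·H2O in AcOH at rt should form C4–C5 and C9–C10 by two 6-endo radical additions, the tertiary β-silyl radical at C8 being oxidised by divalent copper to the C8(17) alkene with loss of silicon. The chair-like course known for this reaction type places the ester axial, so 27 is reached directly and step 14 is skipped. Nothing in this sequence controls the bicycle relative to C13, so 27 would be accompanied by its diastereomer with the mirror-image decalin F2. The pair would be reduced as in step 15 to 28 and the corresponding diastereomeric alcohol F3, and separated as camphanates in the way laid out for step 12. The fallback comes back to the route at 28.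

Step 12. The copper carbenoid may discriminate poorly between the two faces of the C5=C10 alkene. Because C13 is remote, the minor cyclopropane is a diastereomer that cannot be removed and is carried through the key step. The fallback replaces reliance on catalyst control alone by separation of covalent diastereomers next to the ring system. It sets out from 28 (then contaminated by the alcohol of the mirror-image series): acylation with (1S)-camphanic chloride (pyridine, DMAP, 60 °C) would give the 3-O-[(1S)-camphanoyl] ester of 28 F4 and the 3-O-[(1S)-camphanoyl] ester of the mirror-image-decalin alcohol F5. These two differ in the relation of the bicycle to the adjacent camphanoyl group and should separate by chromatography or crystallisation. Methanolysis of F4 (K2CO3, MeOH) would come back to the route at stereochemically homogeneous 28.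

Step 4. The allylsilane may be protodesilylated, or the alkene geometry may leak, under the hot and weakly acidic Claisen conditions. The fallback builds the trisubstituted alkene by two stereospecific cross-couplings on a 1,1-dibromoalkene. It sets out from 4: dibromo-olefination (CBr4, PPh3, CH2Cl2, 0 °C) would give tert-butyl{[(3S)-7,7-dibromo-3-methylhept-6-en-1-yl]oxy}diphenylsilane F6. A Negishi coupling with BrZnCH2CH2CO2Et catalysed by PdCl2(DPEphos) should replace selectively the bromine trans to the alkyl chain and give ethyl (4Z,8S)-4-bromo-10-[(tert-butyldiphenylsilyl)oxy]-8-methyldec-4-enoate F7. A second Negishi coupling with Me3SiCH2ZnCl catalysed by Pd(t-Bu3P)2 should replace the remaining bromine with retention and come back to the route at 10.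

Further compounds
F1 | step 13 | 2-(trimethylsilyl)ethyl (6E,10Z,14S)-16-[(tert-butyldiphenylsilyl)oxy]-2,6,14-trimethyl-3-oxo-10-[(trimethylsilyl)methyl]hexadeca-6,10-dienoate (C2 epimers) | C[Si](C)(C)CCOC(=O)C(C)C(=O)CC/C(C)=C/CC/C(C[Si](C)(C)C)=C/CC[C@H](C)CCO[Si](c1ccccc1)(c1ccccc1)C(C)(C)C
F2 | step 13 | diastereomer of 27 with the mirror-image decalin (C4, C5, C9, C10 inverted, 13S unchanged) | C=C1CC[C@H]2[C@@](C)(CCC(=O)[C@@]2(C)C(=O)OCC[Si](C)(C)C)[C@@H]1CC[C@H](C)CCO[Si](c1ccccc1)(c1ccccc1)C(C)(C)C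
F3 | step 13 | diastereomer of 28 with the mirror-image decalin (C3, C4, C5, C9, C10 inverted, 13S unchanged) | C=C1CC[C@H]2[C@@](C)(CC[C@@H](O)[C@@]2(C)C(=O)OCC[Si](C)(C)C)[C@@H]1CC[C@H](C)CCO[Si](c1ccccc1)(c1ccccc1)C(C)(C)C
F4 | step 12 | 3-O-[(1S)-camphanoyl] ester of 28 | C=C1CC[C@@H]2[C@](C)(CC[C@H](OC(=O)[C@@]34CC[C@@](C)(C(=O)O3)C4(C)C)[C@]2(C)C(=O)OCC[Si](C)(C)C)[C@H]1CC[C@H](C)CCO[Si](c1ccccc1)(c1ccccc1)C(C)(C)C
F5 | step 12 | 3-O-[(1S)-camphanoyl] ester of the mirror-image-decalin alcohol | C=C1CC[C@H]2[C@@](C)(CC[C@@H](OC(=O)[C@@]34CC[C@@](C)(C(=O)O3)C4(C)C)[C@@]2(C)C(=O)OCC[Si](C)(C)C)[C@@H]1CC[C@H](C)CCO[Si](c1ccccc1)(c1ccccc1)C(C)(C)C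
F6 | step 4 | tert-butyl{[(3S)-7,7-dibromo-3-methylhept-6-en-1-yl]oxy}diphenylsilane | BrC(Br)=CCC[C@H](C)CCO[Si](c1ccccc1)(c1ccccc1)C(C)(C)C
F7 | step 4 | ethyl (4Z,8S)-4-bromo-10-[(tert-butyldiphenylsilyl)oxy]-8-methyldec-4-enoate | CCOC(=O)CC/C(Br)=C/CC[C@H](C)CCO[Si](c1ccccc1)(c1ccccc1)C(C)(C)C
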